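## Retrosynthetic overview

1. The target is epicatechin-(4β→8)-4β-carboxymethylepicatechin. Both flavan units, all four rings and the four C2/C3 stereocentres come intact from (−)-epicatechin, so no ring is formed in the route.
2. Last step: global O-debenzylation. Before it: the interflavan C4–C8 bond, made by SN1 Friedel–Crafts coupling of a 4β-acetoxy electrophile with the C8-unsubstituted 4β-carboxymethyl nucleophile.
3. The lower-unit C4–CH2CO2H bond is traced back to the same 4β-acetate through a 1,3 O→C shift of its silyl ketene acetal, so the acetate is both leaving group and carbon source.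
4. Key step: benzylic C4–H acetoxylation (C–O bond formation) of tetra-O-benzylepicatechin. This one intermediate feeds both halves and sets up both C4 stereocentres.

Assumption: bulk tea-derived (−)-epicatechin counts as a cheap commercial starting material; flavan numbering is used (O1, C2, C3, C4, ring A C5–C8, primes for ring B), and β is the face opposite the 3-OH and the C2 aryl group.

## Route

Step 1
Reactants: 1 (−)-epicatechin; 2 benzyl bromide
Product: 3 5,7,3',4'-tetra-O-benzyl-(−)-epicatechin [(2R,3R)-5,7-bis(benzyloxy)-2-[3,4-bis(benzyloxy)phenyl]-3,4-dihydro-2H-chromen-3-ol]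
Conditions: BnBr (4.2 equiv), K2CO3 (4.5 equiv), DMF, 0 °C → rt
Reagents that add atoms: benzyl bromide, BrCc1ccccc1
Why: Williamson ether synthesis in which K2CO3 deprotonates only the four phenols (pKa about 9–10) and leaves the secondary 3-OH (pKa about 16) free, with no stereocentre touched.

Step 2
Reactants: 3 5,7,3',4'-tetra-O-benzyl-(−)-epicatechin; 4 acetic acid
Product: 5 4β-acetoxy-5,7,3',4'-tetra-O-benzylepicatechin [(2R,3S,4S)-5,7-bis(benzyloxy)-2-[3,4-bis(benzyloxy)phenyl]-3-hydroxy-3,4-dihydro-2H-chromen-4-yl acetate; 3-OH and 4-OAc trans]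
Conditions: DDQ (1.6 equiv), AcOH (10 equiv), dry CH2Cl2, 0 °C → rt; chromatography on Et3N-deactivated silica
Reagents that add atoms: acetic acid, CC(=O)O
Why: DDQ-mediated benzylic C–H oxidation (hydride abstraction at C4, assisted by the 5-, 7- and 1-oxygens) gives the C4 cation, which acetic acid traps on the β face anti to the axial 3-OH to set the 4β C–O centre, and the remaining pseudo-equatorial C4–H is misaligned with ring A so over-oxidation stops.

Step 3
Reactants: 5 4β-acetoxy-5,7,3',4'-tetra-O-benzylepicatechin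
Product: 8 5,7,3',4'-tetra-O-benzyl-4β-carboxymethylepicatechin [2-[(2R,3R,4S)-5,7-bis(benzyloxy)-2-[3,4-bis(benzyloxy)phenyl]-3-hydroxy-3,4-dihydro-2H-chromen-4-yl]acetic acid], via silyl ketene acetal 6 (not isolated), via trimethylsilyl ester 7 (not isolated)
Conditions: Me3SiCl (3 equiv), LiN(SiMe3)2 (2.1 equiv), THF, −78 °C; evaporate; Me3SiOTf (0.2 equiv), CH2Cl2, −78 → −30 °C; aq. citric acid, THF, rt
Reagents that add atoms: none
Why: Proposed new method: Ireland-type enolisation–silylation converts the C4 acetate into an O-flavanyl silyl ketene acetal (the 3-OH is capped as OSiMe3 in the same operation), and catalytic Me3Si+ then silylates the C4–O oxygen so that the trialkoxy-stabilised C4 benzylic cation and the released ketene bis(silyl) acetal fragment part as a contact ion pair and recombine through carbon on the β face, anti to the 3-OSiMe3 group, which sets the 4S (4β) centre and turns the acetate C–O bond into the C4–CH2CO2H unit without any external carbon source, the ketene acetal (far more nucleophilic than ring A) outrunning self-condensation; the closest known reaction types are the Lewis-acid-catalysed ionic 1,3 O→C (Claisen-type) rearrangement of benzyl vinyl ethers and ketene acetals, Ireland–Claisen enolate silylation, and Mukaiyama-type SN1 alkylation of benzylic acetates with silyl ketene acetals.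

Step 4
Reactants: 5 4β-acetoxy-5,7,3',4'-tetra-O-benzylepicatechin; 8 5,7,3',4'-tetra-O-benzyl-4β-carboxymethylepicatechin
Product: 9 octa-O-benzyl epicatechin-(4β→8)-4β-carboxymethylepicatechin [2-[(2R,3R,4S)-5,7-bis(benzyloxy)-2-[3,4-bis(benzyloxy)phenyl]-8-[(2R,3R,4R)-5,7-bis(benzyloxy)-2-[3,4-bis(benzyloxy)phenyl]-3-hydroxy-3,4-dihydro-2H-chromen-4-yl]-3-hydroxy-3,4-dihydro-2H-chromen-4-yl]acetic acid]
Conditions: 8 (2.5 equiv, excess recovered), Me3SiOTf (0.1 equiv), CH2Cl2, −78 °C; Et3N quench, pH 4 work-up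
Reagents that add atoms: none
Why: Lewis-acid-catalysed SN1 Friedel–Crafts interflavan coupling in which the ionised 4β-acetate of 5 is attacked by C8 of 8 (the less hindered ring A position, C6 being flanked by two benzyloxy groups) on the β face anti to the 3-OH, giving the 4β→8 bond with 4R configuration, while the excess of 8 suppresses self-condensation of 5.

Step 5
Reactants: 9 octa-O-benzyl epicatechin-(4β→8)-4β-carboxymethylepicatechin
Product: 10 epicatechin-(4β→8)-4β-carboxymethylepicatechin (target) [2-[(2R,3R,4S)-2-(3,4-dihydroxyphenyl)-8-[(2R,3R,4R)-2-(3,4-dihydroxyphenyl)-3,5,7-trihydroxy-3,4-dihydro-2H-chromen-4-yl]-3,5,7-trihydroxy-3,4-dihydro-2H-chromen-4-yl]acetic acid]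
Conditions: H2 (1 atm), Pd(OH)2/C, THF/MeOH/H2O, rt; filter, lyophilise
Reagents that add atoms: none
Why: Heterogeneous catalytic hydrogenolysis cleaves the eight benzyl ethers under neutral conditions that leave the interflavan bond, the free acid and all six stereocentres untouched.

## Compound list

1 | (−)-epicatechin, (2R,3R)-2-(3,4-dihydroxyphenyl)-3,4-dihydro-2H-chromene-3,5,7-triol | C1c2c(O)cc(O)cc2O[C@H](c2ccc(O)c(O)c2)[C@@H]1O | starting material
2 | benzyl bromide | BrCc1ccccc1 | starting material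
3 | 5,7,3',4'-tetra-O-benzyl-(−)-epicatechin, (2R,3R) | C1c2c(OCc3ccccc3)cc(OCc3ccccc3)cc2O[C@H](c2ccc(OCc3ccccc3)c(OCc3ccccc3)c2)[C@@H]1O | intermediate
4 | acetic acid | CC(=O)O | starting material
5 | 4β-acetoxy-5,7,3',4'-tetra-O-benzylepicatechin, (2R,3S,4S) | CC(=O)O[C@H]1c2c(OCc3ccccc3)cc(OCc3ccccc3)cc2O[C@H](c2ccc(OCc3ccccc3)c(OCc3ccccc3)c2)[C@@H]1O | intermediate
6 | 5,7,3',4'-tetra-O-benzyl-3-O-trimethylsilyl-4β-O-[1-(trimethylsilyloxy)ethenyl]epicatechin (silyl ketene acetal of 5), (2R,3S,4S) | C=C(O[Si](C)(C)C)O[C@H]1c2c(OCc3ccccc3)cc(OCc3ccccc3)cc2O[C@H](c2ccc(OCc3ccccc3)c(OCc3ccccc3)c2)[C@@H]1O[Si](C)(C)C | intermediate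
7 | trimethylsilyl 2-[(2R,3R,4S)-5,7-bis(benzyloxy)-2-[3,4-bis(benzyloxy)phenyl]-3-(trimethylsilyloxy)-3,4-dihydro-2H-chromen-4-yl]acetate | C[Si](C)(C)OC(=O)C[C@H]1c2c(OCc3ccccc3)cc(OCc3ccccc3)cc2O[C@H](c2ccc(OCc3ccccc3)c(OCc3ccccc3)c2)[C@@H]1O[Si](C)(C)C | intermediate
8 | 5,7,3',4'-tetra-O-benzyl-4β-carboxymethylepicatechin, (2R,3R,4S) | O=C(O)C[C@H]1c2c(OCc3ccccc3)cc(OCc3ccccc3)cc2O[C@H](c2ccc(OCc3ccccc3)c(OCc3ccccc3)c2)[C@@H]1O | intermediate
9 | octa-O-benzyl epicatechin-(4β→8)-4β-carboxymethylepicatechin, upper unit (2R,3R,4R), lower unit (2R,3R,4S) | O=C(O)C[C@H]1c2c(OCc5ccccc5)cc(OCc5ccccc5)c([C@H]3c4c(OCc5ccccc5)cc(OCc5ccccc5)cc4O[C@H](c4ccc(OCc5ccccc5)c(OCc5ccccc5)c4)[C@@H]3O)c2O[C@H](c2ccc(OCc5ccccc5)c(OCc5ccccc5)c2)[C@@H]1O | intermediate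
10 | epicatechin-(4β→8)-4β-carboxymethylepicatechin, upper unit (2R,3R,4R), lower unit (2R,3R,4S) | O=C(O)C[C@H]1c2c(O)cc(O)c([C@H]3c4c(O)cc(O)cc4O[C@H](c4ccc(O)c(O)c4)[C@@H]3O)c2O[C@H](c2ccc(O)c(O)c2)[C@@H]1O | target

## Step count and risks

Total steps: 5. Longest linear sequence: 5 (1 → 3 → 5 → 8 → 9 → 10); compound 5 is used twice, as precursor of 8 and as coupling partner.

**Step 3 (the proposed new 1,3 O→C acetate shift).** It can fail through C-silylation of the acetate enolate, or through ionisation of 5 or 6 before the ketene acetal is in place, which would lead to oligomers. The fallback uses known chemistry and sets out from 5. An intermolecular Mukaiyama-type SN1 substitution with commercial 1-(tert-butyldimethylsilyloxy)-1-methoxyethene (BF3·OEt2, CH2Cl2, −78 °C) gives 5,7,3',4'-tetra-O-benzyl-4β-(methoxycarbonylmethyl)epicatechin F1, the nucleophile again entering β, anti to the 3-OH. Saponification with LiOH in THF/H2O and mild acidification then returns to the route at 8.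

**Step 4 (interflavan coupling).** The risk is self-condensation of 5 through its own C8, together with some 4→6 isomer. The fallback is the C8-capping strategy and sets out from 3. Bromination with NBS (CH2Cl2, −78 °C) gives 8-bromo-5,7,3',4'-tetra-O-benzylepicatechin F2. DDQ/AcOH oxidation as in step 2 gives 4β-acetoxy-8-bromo-5,7,3',4'-tetra-O-benzylepicatechin F3, which can no longer act as a nucleophile. Equimolar coupling of F3 with 8 (Me3SiOTf, CH2Cl2, −78 °C) gives octa-O-benzyl 8-bromoepicatechin-(4β→8)-4β-carboxymethylepicatechin F4, with bromine on C8 of the upper unit. Hydrogenolysis (H2, Pd(OH)2/C, Et3N, THF/MeOH/H2O) removes the bromine and the eight benzyl groups together, so the fallback comes back to the route at 10.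

**Step 2 (C4–H acetoxylation).** The 4β-acetate may be too labile to isolate cleanly or may form in low yield. The fallback sets out from 3 and uses the well-established ether leaving group. DDQ with 2-ethoxyethanol in CH2Cl2 gives 4β-(2-ethoxyethoxy)-5,7,3',4'-tetra-O-benzylepicatechin F5. This ether serves as the C4 electrophile in both carbon–carbon bond formations. With 1-(tert-butyldimethylsilyloxy)-1-methoxyethene and Me3SiOTf it gives 5,7,3',4'-tetra-O-benzyl-4β-(methoxycarbonylmethyl)epicatechin F1, and LiOH hydrolysis returns to the route at 8. With 8 and catalytic Me3SiOTf at −78 °C it returns to the route at 9.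

## Further compounds

F1 | step 3 | 5,7,3',4'-tetra-O-benzyl-4β-(methoxycarbonylmethyl)epicatechin (methyl ester of 8) | COC(=O)C[C@H]1c2c(OCc3ccccc3)cc(OCc3ccccc3)cc2O[C@H](c2ccc(OCc3ccccc3)c(OCc3ccccc3)c2)[C@@H]1O
F2 | step 4 | 8-bromo-5,7,3',4'-tetra-O-benzylepicatechin | C1c2c(OCc3ccccc3)cc(OCc3ccccc3)c(Br)c2O[C@H](c2ccc(OCc3ccccc3)c(OCc3ccccc3)c2)[C@@H]1O
F3 | step 4 | 4β-acetoxy-8-bromo-5,7,3',4'-tetra-O-benzylepicatechin | CC(=O)O[C@H]1c2c(OCc3ccccc3)cc(OCc3ccccc3)c(Br)c2O[C@H](c2ccc(OCc3ccccc3)c(OCc3ccccc3)c2)[C@@H]1O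
F4 | step 4 | octa-O-benzyl 8-bromoepicatechin-(4β→8)-4β-carboxymethylepicatechin (Br on C8 of the upper unit) | O=C(O)C[C@H]1c2c(OCc5ccccc5)cc(OCc5ccccc5)c([C@H]3c4c(OCc5ccccc5)cc(OCc5ccccc5)c(Br)c4O[C@H](c4ccc(OCc5ccccc5)c(OCc5ccccc5)c4)[C@@H]3O)c2O[C@H](c2ccc(OCc5ccccc5)c(OCc5ccccc5)c2)[C@@H]1O
F5 | step 2 | 4β-(2-ethoxyethoxy)-5,7,3',4'-tetra-O-benzylepicatechin | CCOCCO[C@H]1c2c(OCc3ccccc3)cc(OCc3ccccc3)cc2O[C@H](c2ccc(OCc3ccccc3)c(OCc3ccccc3)c2)[C@@H]1O
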